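**Plan**

1. Retrosynthetic cuts, in order: the 7'-O-methyl ether and the two aryl–acyl bonds (C8'–CHO, C6'–COiBu); a C4' carbonyl is put back; the spiro O1'–C2 bond (retro-oxa-Michael to exocyclic enone 10); the pinane ring bond C4–C5, with a carboxyl put back on C5 (dienone acid 9); the C2–alkyne bond, giving vinyl ketone 3 and aryl alkyne 7. Pinane numbering: C1/C5 bridgeheads, C2 spiro carbon, C3/C4 ring CH2, C6 = CMe2, C7 = CH2 bridge.
2. Forward order of rings: cyclobutane (bought as (−)-verbenone and cleaved to acid 2), open dienone, six-membered carbocycle of the pinane (step 7), pyran ring (step 8), then the arene substituents.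
3. Enabling feature: the cyclobutane C1–C6–C5–C7 holds C1 and C5 1,3-cis, so the arm C2–C3=C4 on C1 can bridge to C5 on one face only. C5 carries a carboxyl (traceless radical precursor). The sp2 carbon C2 is conjugated through C3' to the C4' aryl ketone, which makes C4 the electrophilic δ-terminus and later makes C2 the oxa-Michael acceptor.
4. Stereochemistry: C1 comes from the chiral pool and is never touched; C5 is fixed by the bridge geometry in step 7; spiro C2 is set in step 8 by phenoxide attack anti to the gem-dimethyl bridge.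
5. Helpers and their removal: CO2H on C5 (lost as CO2 in step 7), C4'=O (step 9), MOM ethers (step 8), methyl ether (step 12).

Key step: step 7

Assumption (chemistry): elements that a later step erases (the carbinol centre of 8, the C=C geometry of 9 and 10) are carried as mixtures and left unspecified in the SMILES.

**Route**

Step 1
Reactants: 1 (1S,5S)-(−)-verbenone
Product: 2 (1S,3R)-3-acetyl-2,2-dimethylcyclobutane-1-carboxylic acid [(−)-cis-pinononic acid]
Conditions: RuCl3·xH2O (2 mol%), NaIO4 (4.2 equiv), CCl4/MeCN/H2O, rt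
Reagents that add atoms: sodium periodate, [Na+].[O-]I(=O)(=O)=O
Why: RuO4 (octavalent ruthenium, formed in situ and recycled by NaIO4) cleaves the enone C=C bond and the resulting α-keto acid loses CO2 (RuO4-catalysed oxidative cleavage), while both ring stereocentres stay untouched, so the cis keto acid should be obtained in the enantiomeric form fixed by the terpene.

Step 2
Reactants: 2 (1S,3R)-3-acetyl-2,2-dimethylcyclobutane-1-carboxylic acid
Product: 3 (1S,3R)-3-acryloyl-2,2-dimethylcyclobutane-1-carboxylic acid
Conditions: (CH2O)n (2 equiv), i-Pr2NH·CF3CO2H (1 equiv), CF3CO2H (10 mol%), BHT (trace), THF, 65 °C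
Reagents that add atoms: paraformaldehyde (as formaldehyde), C=O
Why: Mannich condensation followed by β-elimination of the amine (direct α-methylenation) turns the acetyl methyl into a vinyl group; only the methyl can give an enone, and enolization toward the ring carbon (an exocyclic cyclobutylidene beside the quaternary carbon) is disfavoured, which protects the α-stereocentre, and no new stereocentre arises.

Step 3
Reactants: 4 1-(2,6-dihydroxy-4-methoxyphenyl)ethan-1-one
Product: 5 1-[4-methoxy-2,6-bis(methoxymethoxy)phenyl]ethan-1-one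
Conditions: NaH (2.1 equiv), MOMCl (2.2 equiv), DMF, 0 °C to rt
Reagents that add atoms: chloromethyl methyl ether, COCCl
Why: Williamson etherification of both hydrogen-bonded phenoxides; the MOM groups keep the phenols from adding to the dienone before the key step and tolerate amide bases and organolithium reagents.

Step 4
Reactants: 5 1-[4-methoxy-2,6-bis(methoxymethoxy)phenyl]ethan-1-one
Product: 7 2-ethynyl-5-methoxy-1,3-bis(methoxymethoxy)benzene, via enol phosphate 6 (not isolated)
Conditions: LiN(i-Pr)2 (1.1 equiv), THF, −78 °C; ClP(O)(OEt)2, −78 °C to rt; then LiN(i-Pr)2 (2.5 equiv), −78 °C to rt; aq. NH4Cl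
Reagents that add atoms: none
Why: Methyl ketone to terminal alkyne by O-phosphorylation of the kinetic enolate and base-induced elimination of diethyl phosphate from the enol phosphate; the acetylide is protonated on work-up and no stereocentre is involved.

Step 5
Reactants: 3 (1S,3R)-3-acryloyl-2,2-dimethylcyclobutane-1-carboxylic acid, 7 2-ethynyl-5-methoxy-1,3-bis(methoxymethoxy)benzene
Product: 8 (1S,3R)-3-{3-hydroxy-5-[4-methoxy-2,6-bis(methoxymethoxy)phenyl]pent-1-en-4-yn-3-yl}-2,2-dimethylcyclobutane-1-carboxylic acid (both carbinol epimers)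
Conditions: 7 (2.3 equiv), n-BuLi (2.2 equiv), THF, −78 °C; then 3, −78 °C; aq. NH4Cl, then pH 4
Reagents that add atoms: none
Why: 1,2-Addition of a hard lithium acetylide to the vinyl ketone carbonyl (alkynylation; the first equivalent only deprotonates the acid and returns as 7) should give the tertiary propargylic, allylic alcohol; the carbinol centre forms without control, which is harmless because it becomes sp2 in step 6.

Step 6
Reactants: 8 (1S,3R)-3-{3-hydroxy-5-[4-methoxy-2,6-bis(methoxymethoxy)phenyl]pent-1-en-4-yn-3-yl}-2,2-dimethylcyclobutane-1-carboxylic acid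
Product: 9 (1S,3R)-3-{5-[4-methoxy-2,6-bis(methoxymethoxy)phenyl]-5-oxopenta-1,3-dien-3-yl}-2,2-dimethylcyclobutane-1-carboxylic acid (E/Z mixture)
Conditions: TsOH·H2O (5 mol%), THF/H2O (20:1), 0 °C to rt
Reagents that add atoms: water, O
Why: Meyer–Schuster rearrangement: acid-promoted loss of water gives a cation whose charge rests mainly on the alkyne carbon next to the trioxygenated arene, water adds there and the allenol tautomerizes irreversibly to the aryl ketone, so the reversible side paths (return at the carbinol carbon, capture at the vinyl terminus, lactonization by the cis acid) should drain into dienone 9, while catalytic acid at low temperature leaves the MOM ethers and the ring stereocentres intact.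

Step 7
Reactants: 9 (1S,3R)-3-{5-[4-methoxy-2,6-bis(methoxymethoxy)phenyl]-5-oxopenta-1,3-dien-3-yl}-2,2-dimethylcyclobutane-1-carboxylic acid
Product: 10 2-[(1R,5S)-6,6-dimethylbicyclo[3.1.1]heptan-2-ylidene]-1-[4-methoxy-2,6-bis(methoxymethoxy)phenyl]ethan-1-one (E/Z mixture)
Conditions: Ir[dF(CF3)ppy]2(dtbbpy)PF6 (2 mol%), K2HPO4 (1.2 equiv), degassed DMF (5 mM), 450 nm LEDs, rt
Reagents that add atoms: none
Why: Proposed new method: the photoexcited trivalent iridium complex oxidizes the carboxylate of 9, loss of CO2 leaves a secondary cyclobutyl radical at C5, this radical adds to the terminal (δ) carbon C4 of the dienone held over the same ring face by C1, and the resulting keto-pentadienyl radical is reduced by divalent iridium and protonated to enone 10. The closest known reaction types are the photoredox decarboxylative Giese addition of carboxylic acids to Michael acceptors and endo-mode radical cyclizations onto enones whose carbonyl lies in the tether; what is new is the vinylogous (1,6) acceptor and the bridged bicyclo[3.1.1]heptane that results. The six-membered ring C1–C2–C3–C4–C5–C6 (or –C7) closes in the 6-endo-trig mode, the attacked C3=C4 bond lying inside the new ring. The only new stereocentre, C5, can form in one sense only, because the three-carbon arm must span the 1,3-cis positions of the cyclobutane; the planar radical erases the old C5 configuration, and the untouched C1 centre inherited from 2 alone fixes the absolute configuration of both bridgeheads. The step needs 6-endo over 5-exo attack, which is secured by polarity matching (nucleophilic alkyl radical, unsubstituted electrophilic δ-terminus), by the delocalized product radical as against a primary one, and by the much higher strain of the bicyclo[2.1.1]hexane that 5-exo closure would give. High dilution and the absence of a hydrogen-atom donor should keep the radical alive until it cyclizes, and any β,γ-unsaturated isomer formed on protonation converges in step 8.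

Step 8
Reactants: 10 2-[(1R,5S)-6,6-dimethylbicyclo[3.1.1]heptan-2-ylidene]-1-[4-methoxy-2,6-bis(methoxymethoxy)phenyl]ethan-1-one
Product: 12 (1R,2R,5S)-5'-hydroxy-7'-methoxy-6,6-dimethylspiro[bicyclo[3.1.1]heptane-2,2'-chroman]-4'-one, via bis-phenol enone 11 (not isolated)
Conditions: TsOH·H2O (0.2 equiv), MeOH, rt to 40 °C; then K2CO3 (0.5 equiv), 0 °C
Reagents that add atoms: none
Why: Acid-catalysed acetal exchange with methanol removes both MOM groups, and on mild basification either of the two equivalent phenoxides adds to the β-carbon C2 of the exocyclic enone (6-endo-trig oxa-Michael, the ring-closing half of a Kabbe chromanone synthesis); the spiro stereocentre should be set under kinetic control by attack on the face of C2 anti to the gem-dimethyl bridge, which places the oxygen on the side of the CH2 bridge as in the target.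

Step 9
Reactants: 12 (1R,2R,5S)-5'-hydroxy-7'-methoxy-6,6-dimethylspiro[bicyclo[3.1.1]heptane-2,2'-chroman]-4'-one
Product: 14 (1R,2R,5S)-7'-methoxy-6,6-dimethylspiro[bicyclo[3.1.1]heptane-2,2'-chroman]-5'-ol, via ethyl carbonate 13 (not isolated)
Conditions: ClCO2Et (1.2 equiv), Et3N (1.5 equiv), THF, 0 °C; then NaBH4 (4 equiv), THF/H2O, 0 °C to rt
Reagents that add atoms: none
Why: Reductive deoxygenation of an o-hydroxyaryl ketone through its ethyl carbonate: NaBH4 reduces the ketone, the carbonate migrates to the benzylic alkoxide and leaves to give an o-quinone methide, which takes up a second hydride, so the helper carbonyl becomes CH2 and the 5'-phenol is returned under non-acidic conditions that touch neither the spiro ether nor the stereocentres.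

Step 10
Reactants: 14 (1R,2R,5S)-7'-methoxy-6,6-dimethylspiro[bicyclo[3.1.1]heptane-2,2'-chroman]-5'-ol
Product: 15 1-[(1R,2R,5S)-5'-hydroxy-7'-methoxy-6,6-dimethylspiro[bicyclo[3.1.1]heptane-2,2'-chroman]-6'-yl]-3-methylbutan-1-one
Conditions: i-BuCOCl (1.2 equiv), TiCl4 (2.2 equiv), CH2Cl2, −40 to 0 °C; ice-water
Reagents that add atoms: 3-methylbutanoyl chloride (isovaleryl chloride), CC(C)CC(=O)Cl
Why: Friedel–Crafts acylation directed by the titanium phenoxide (ortho-acylation of a phenol): the acyl group should be delivered to C6', the only free position ortho to the 5'-OH, to give the chelated o-hydroxy ketone, and the low temperature is chosen to spare the tertiary spiro ether.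

Step 11
Reactants: 15 1-[(1R,2R,5S)-5'-hydroxy-7'-methoxy-6,6-dimethylspiro[bicyclo[3.1.1]heptane-2,2'-chroman]-6'-yl]-3-methylbutan-1-one
Product: 16 (1R,2R,5S)-5'-hydroxy-7'-methoxy-6,6-dimethyl-6'-(3-methylbutanoyl)spiro[bicyclo[3.1.1]heptane-2,2'-chroman]-8'-carbaldehyde
Conditions: POCl3 (1.5 equiv), DMF, 0 to 45 °C; then H2O
Reagents that add atoms: N,N-dimethylformamide, CN(C)C=O; water, O
Why: Vilsmeier–Haack formylation at C8', the last free ring position, which is activated by the flanking methoxy and ring oxygens and lies para to the phenol, so no regiochemical choice remains.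

Step 12
Reactants: 16 (1R,2R,5S)-5'-hydroxy-7'-methoxy-6,6-dimethyl-6'-(3-methylbutanoyl)spiro[bicyclo[3.1.1]heptane-2,2'-chroman]-8'-carbaldehyde
Product: 17 Euglobal G3, (1R,2R,5S)-5',7'-dihydroxy-6,6-dimethyl-6'-(3-methylbutanoyl)spiro[bicyclo[3.1.1]heptane-2,2'-chroman]-8'-carbaldehyde
Conditions: LiCl (5 equiv), DMF, 120 °C; dilute citric acid work-up
Reagents that add atoms: none
Why: Nucleophilic O-demethylation (SN2 attack of chloride on the methyl group): the methoxy group is activated by two ortho carbonyl groups, and the Lewis-acid-free conditions should spare the acid-labile tertiary spiro ether, the aldehyde and all stereocentres.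

**Compound list**

1 | (1S,5S)-(−)-verbenone | CC1=CC(=O)[C@H]2C[C@@H]1C2(C)C | starting material
2 | (1S,3R)-3-acetyl-2,2-dimethylcyclobutane-1-carboxylic acid | CC(=O)[C@@H]1C[C@H](C(=O)O)C1(C)C | intermediate
3 | (1S,3R)-3-acryloyl-2,2-dimethylcyclobutane-1-carboxylic acid | C=CC(=O)[C@@H]1C[C@H](C(=O)O)C1(C)C | intermediate
4 | 1-(2,6-dihydroxy-4-methoxyphenyl)ethan-1-one | CC(=O)c1c(O)cc(OC)cc1O | starting material
5 | 1-[4-methoxy-2,6-bis(methoxymethoxy)phenyl]ethan-1-one | CC(=O)c1c(OCOC)cc(OC)cc1OCOC | intermediate
6 | diethyl 1-[4-methoxy-2,6-bis(methoxymethoxy)phenyl]ethenyl phosphate | C=C(OP(=O)(OCC)OCC)c1c(OCOC)cc(OC)cc1OCOC | intermediate (not isolated)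
7 | 2-ethynyl-5-methoxy-1,3-bis(methoxymethoxy)benzene | C#Cc1c(OCOC)cc(OC)cc1OCOC | intermediate
8 | (1S,3R)-3-{3-hydroxy-5-[4-methoxy-2,6-bis(methoxymethoxy)phenyl]pent-1-en-4-yn-3-yl}-2,2-dimethylcyclobutane-1-carboxylic acid (carbinol epimers) | C=CC(O)(C#Cc1c(OCOC)cc(OC)cc1OCOC)[C@@H]1C[C@H](C(=O)O)C1(C)C | intermediate
9 | (1S,3R)-3-{5-[4-methoxy-2,6-bis(methoxymethoxy)phenyl]-5-oxopenta-1,3-dien-3-yl}-2,2-dimethylcyclobutane-1-carboxylic acid (E/Z) | COCOc1cc(OC)cc(OCOC)c1C(=O)C=C(C=C)[C@@H]1C[C@H](C(=O)O)C1(C)C | intermediate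
10 | 2-[(1R,5S)-6,6-dimethylbicyclo[3.1.1]heptan-2-ylidene]-1-[4-methoxy-2,6-bis(methoxymethoxy)phenyl]ethan-1-one (E/Z) | COCOc1cc(OC)cc(OCOC)c1C(=O)C=C1CC[C@H]2C[C@@H]1C2(C)C | intermediate
11 | 1-(2,6-dihydroxy-4-methoxyphenyl)-2-[(1R,5S)-6,6-dimethylbicyclo[3.1.1]heptan-2-ylidene]ethan-1-one | COc1cc(O)c(C(=O)C=C2CC[C@H]3C[C@@H]2C3(C)C)c(O)c1 | intermediate (not isolated)
12 | (1R,2R,5S)-5'-hydroxy-7'-methoxy-6,6-dimethylspiro[bicyclo[3.1.1]heptane-2,2'-chroman]-4'-one | Oc1cc(OC)cc2c1C(=O)C[C@@]1(CC[C@H]3C[C@@H]1C3(C)C)O2 | intermediate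
13 | ethyl (1R,2R,5S)-7'-methoxy-6,6-dimethyl-4'-oxospiro[bicyclo[3.1.1]heptane-2,2'-chroman]-5'-yl carbonate | CCOC(=O)Oc1cc(OC)cc2c1C(=O)C[C@@]1(CC[C@H]3C[C@@H]1C3(C)C)O2 | intermediate (not isolated)
14 | (1R,2R,5S)-7'-methoxy-6,6-dimethylspiro[bicyclo[3.1.1]heptane-2,2'-chroman]-5'-ol | Oc1cc(OC)cc2c1CC[C@@]1(CC[C@H]3C[C@@H]1C3(C)C)O2 | intermediate
15 | 1-[(1R,2R,5S)-5'-hydroxy-7'-methoxy-6,6-dimethylspiro[bicyclo[3.1.1]heptane-2,2'-chroman]-6'-yl]-3-methylbutan-1-one | CC(C)CC(=O)c1c(OC)cc2c(c1O)CC[C@@]1(CC[C@H]3C[C@@H]1C3(C)C)O2 | intermediate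
16 | (1R,2R,5S)-5'-hydroxy-7'-methoxy-6,6-dimethyl-6'-(3-methylbutanoyl)spiro[bicyclo[3.1.1]heptane-2,2'-chroman]-8'-carbaldehyde | CC(C)CC(=O)c1c(OC)c(C=O)c2c(c1O)CC[C@@]1(CC[C@H]3C[C@@H]1C3(C)C)O2 | intermediate
17 | Euglobal G3 | CC(C)CC(=O)c1c(O)c(C=O)c2c(c1O)CC[C@@]1(CC[C@H]3C[C@@H]1C3(C)C)O2 | target

**Step count**

Total steps: 12. Longest linear sequence: 10 steps (1, 2, 5, 6, 7, 8, 9, 10, 11, 12; the arene branch 3, 4, 5–12 is equally long).

**Steps most likely to fail**

1. Step 7 (Proposed new method). The cyclobutyl radical may be reduced or add intermolecularly before it reaches C4, because the 6-endo closure builds a strained bridged ring. Part of the dienone may also rest as its 2H-pyran valence isomer or be consumed by sensitized photochemistry.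
   Fallback (known chemistry, polar closure of the same ring bond): it sets out from 3 and comes back at 12. HBr is added across the enone and the ketone is ketalized in the same flask (Me3SiBr, then 1,2-bis(trimethylsilyloxy)ethane with Me3SiOTf cat.; the silyl ester is hydrolysed on work-up) to give the bromo ketal acid F1. LiN(i-Pr)2 (2.2 equiv, THF, −78 to 0 °C) forms the carboxylate enediolate, whose ring carbon alkylates the primary bromide (6-exo-tet) to give the bridgehead acid F2. Barton reductive decarboxylation (acid chloride, sodium salt of N-hydroxypyridine-2-thione, t-BuSH, light) gives the nopinone ketal F3, and aqueous acid gives (+)-nopinone F4. Kabbe condensation of F4 with acetophenone 4 (pyrrolidine, MeOH, 60 °C) should then give spirochromanone 12.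

2. Step 6. The delocalized cation may be diverted: allylic transposition to an enynol, lactonization by the cis acid, or early loss of a MOM group followed by premature ring closure of the phenol.
   Fallback (aldol route, no alkyne and no cationic rearrangement): it sets out from 3 and 5 and comes back at 9. The lithium enolate of 5 (LiN(i-Pr)2), transmetalated with CeCl3, is added (2.2 equiv, −78 °C) to 3 and should give by 1,2-addition the β-hydroxy ketone F5. F5 is dehydrated through its trifluoroacetate ((CF3CO)2O, Et3N, 0 °C, E1cB) to dienone 9.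

3. Step 10. The Lewis acid may ionize the tertiary spiro ether, with rearrangement of the pinane skeleton, and acylation para to the phenol (C8') may compete.
   Fallback (ortho-specific and free of strong Lewis acids): it sets out from 14 and comes back at 15. Magnesium-mediated ortho-formylation (MgCl2, Et3N, (CH2O)n, MeCN, reflux) can reach only C6' and gives the salicylaldehyde F6. i-BuMgBr (3 equiv, THF, 0 °C) gives the carbinol F7, and oxidation with Dess–Martin periodinane gives ketone 15.

**Further compounds**

F1 | step 7 | (1S,3R)-3-[2-(2-bromoethyl)-1,3-dioxolan-2-yl]-2,2-dimethylcyclobutane-1-carboxylic acid | BrCCC1(OCCO1)[C@@H]1C[C@H](C(=O)O)C1(C)C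
F2 | step 7 | (1R,5R)-6,6-dimethylspiro[bicyclo[3.1.1]heptane-2,2'-[1,3]dioxolane]-5-carboxylic acid | C1COC2(O1)CC[C@@]3(C(=O)O)C[C@@H]2C3(C)C
F3 | step 7 | (1R,5S)-6,6-dimethylspiro[bicyclo[3.1.1]heptane-2,2'-[1,3]dioxolane] | C1COC2(O1)CC[C@H]3C[C@@H]2C3(C)C
F4 | step 7 | (1R,5S)-6,6-dimethylbicyclo[3.1.1]heptan-2-one [(+)-nopinone] | O=C1CC[C@H]2C[C@@H]1C2(C)C
F5 | step 6 | (1S,3R)-3-{3-hydroxy-5-[4-methoxy-2,6-bis(methoxymethoxy)phenyl]-5-oxopent-1-en-3-yl}-2,2-dimethylcyclobutane-1-carboxylic acid (carbinol epimers) | C=CC(O)(CC(=O)c1c(OCOC)cc(OC)cc1OCOC)[C@@H]1C[C@H](C(=O)O)C1(C)C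
F6 | step 10 | (1R,2R,5S)-5'-hydroxy-7'-methoxy-6,6-dimethylspiro[bicyclo[3.1.1]heptane-2,2'-chroman]-6'-carbaldehyde | O=Cc1c(OC)cc2c(c1O)CC[C@@]1(CC[C@H]3C[C@@H]1C3(C)C)O2
F7 | step 10 | 1-[(1R,2R,5S)-5'-hydroxy-7'-methoxy-6,6-dimethylspiro[bicyclo[3.1.1]heptane-2,2'-chroman]-6'-yl]-3-methylbutan-1-ol (carbinol epimers) | CC(C)CC(O)c1c(OC)cc2c(c1O)CC[C@@]1(CC[C@H]3C[C@@H]1C3(C)C)O2
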